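**One step.** In a one-step world, J and D would go straight to X and stay there, so X in percent of the J charged would stand at the ratio [D]/[J] of the charges, 90.0 % in Sunday's flask. The readings show something else, since X climbs and then falls.

| flask | J | D | remark | time |
|---|---|---|---|---|
| Sunday's | 2 M | 1.8 M | the very flask that is asked about, followed so far |  |
| Tuesday's | 2 M | 1.2 M | run made earlier |  |
| flask | 2.0 M | 1.80 M |  | 3.0 h |

| Sunday's: time / min | Sunday's: X / % | Tuesday's: time / min | Tuesday's: X / % |
|---|---|---|---|
| 1.33 | 21.3 | 1.33 | 14.1 |
| 5.00 | 42.7 | 5.00 | 28.4 |
| 15.0 | 36.0 | 20.0 | 22.4 |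
| 50.0 | 28.2 | 80.0 | 18.8 |

(scatter of a reading: 1 percentage point)

1. the best time, 3.0 h at the latest, for X
2. the amount of X, in percent of the J charged, at that time



**Bench rule.** Tuesday's highest reading, turned into X formed per D charged, gives the peak share of D 47.3 %, about half, a reading with the scatter of its run. Multiplied by Sunday's ratio of charges, this share gives 42.6 %, and Sunday's own highest reading, from a different flask, is 42.7 % at 5.00 min. Sunday's reading at 15.0 min is already down at 36.0 %.

**The border.** Counting one X per J, the rule would put every J as X at [D]/[J] = 2.11, so that ratio, a reading with its scatter, is the furthest the rule can reach before control passes from D to J. The asked flask stands well inside it at 0.900, with [D] below [J], and D counts as the limiting reagent. My own reckoning is therefore 42.6 %, near 5.00 min.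

**The forecast.** The forecast gives 43.5 % at 0.1 h, more than my 42.6 %, on the ground that “the best time is the early maximum”.

**The result.** The flask gives 42.5 % at 0.0983 h.

    J + D → G (k = 1.60 M⁻¹ min⁻¹)
    G → X (k = 0.420 min⁻¹)
    J + G → L (k = 0.0440 M⁻¹ min⁻¹)
    G → Z (k = 0.280 min⁻¹)
    X ⇌ E (K = 0.760, k = 0.0410 min⁻¹)

At that time D in the asked flask is down to 2.36 % of its own charge. Charged with 0.72 M of D and otherwise unchanged, a second flask is put by the share at 17.0 %, and its best stands at 17.0 %.

The readings come from a simulation from invented constants; scatter was added.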